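All runs come from a simulation for substances that don't exist, and the scatter is random.

Read the pace of target off the last readings, then follow one molecule of starting material to see where it can end. You asked for a quick number, and this is ours.

the same everywhere: free catalyst 0.44 mM

| run | starting material | second substrate | protic impurity | temperature | remark | time |
|---|---|---|---|---|---|---|
| Monday's | 0.022 M | 0.022 M | 4.4 mM | 95 °C | run made earlier |  |
| Friday's | 0.022 M | 0.088 M | 4.4 mM | 110 °C | run made earlier |  |
| Wednesday's | 0.044 M | 0.044 M | 4.4 mM | 95 °C | run made earlier |  |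
| cedar | 0.022 M | 0.0440 M | 4.40 mM | 100 °C |  | 2.0 h |
| ash | 0.022 M | 0.0440 M | 4.40 mM | 120 °C |  | 2.0 h |

| run | time / min | catalyst intermediate A / % | uncatalysed product / % | starting material / % | target / % |
|---|---|---|---|---|---|
| Monday's | 6.00 | 1.7 | 0.3 | 95.5 | 1.3 |
| Monday's | 10.0 | 2.5 | 0.1 | 92.7 | 3.3 |
| Monday's | 20.0 | 1.2 | 0.4 | 86.7 | 6.4 |
| Monday's | 40.0 | 1.7 | 0.1 | 77.2 | 12.9 |
| Monday's | 80.0 | 1.3 | 1.2 | 60.9 | 25.4 |
| Friday's | 10.0 | 1.9 | 0.7 | 82.4 | 10.3 |
| Friday's | 20.0 | 1.7 | 0.6 | 68.3 | 21.0 |
| Friday's | 25.0 | 1.1 | 1.3 | 61.7 | 25.9 |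
| Friday's | 40.0 | 1.3 | 1.8 | 44.8 | 40.3 |
| Friday's | 50.0 | 1.3 | 1.3 | 34.3 | 49.9 |
| Wednesday's | 6.00 | 0.7 | 0.1 | 96.7 | 0.9 |
| Wednesday's | 10.0 | 1.1 | 0 | 95.1 | 1.3 |
| Wednesday's | 20.0 | 1.1 | 0 | 91.4 | 3.5 |
| Wednesday's | 40.0 | 1.0 | 0.6 | 85.9 | 6.0 |
| Wednesday's | 80.0 | 1.6 | 1.3 | 76.8 | 12.7 |

(scatter of a reading: 0.3 percentage points)



- which of these there is most of at the end, counted by the starting material in it, cedar (uncatalysed product / catalyst intermediate A / starting material / target)
- which of these there is most of at the end, counted by the starting material in it, ash (uncatalysed product / catalyst intermediate A / starting material / target)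
- the largest of these amounts at the end, in percent of the starting material charged, cedar
- the largest of these amounts at the end, in percent of the starting material charged, ash

1. Wednesday's charges of starting material and second substrate were twice Monday's, yet at 80.0 min Wednesday's target fraction was half of Monday's. The two runs therefore read the same amount of target, although both charges changed together, so we take catalyst intermediate A as the resting state.

2. Our pace 0.191 h⁻¹ is the fraction of a 0.022 M charge turned into target per hour at 95 °C, read from Monday's last reading. Friday's gives 0.599 h⁻¹ at 110 °C.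

3. Friday's also held more second substrate, but we credit that growth to temperature. Spreading it evenly on a logarithmic scale multiplies Monday's pace by 1.46 for cedar and by 6.74 for ash.

4. Held steady over 2.0 h, cedar's pace gives an estimated 55.8% target. That exceeds the 44.2% of the charge that can be anything else, so target leads in cedar.

5. Ash's pace would convert 2.57 charges, so ash stops when its starting material is gone, and the forks set its yield. Friday's last reading leaves 13.2% unseen, beside 1.3% uncatalysed product. If the unseen loss takes protic impurity one for one, it is capped at 20.0% of the charge. We expect target in ash between 78.7% and 85.5%.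

6. The forecast says target in both flasks, 56% in cedar and 82% in ash, holding that “the catalyst is essentially saturated”.

The flasks give target as the largest amount in both, 54.8% in cedar and 84.2% in ash.

    starting material + protic impurity → quenched substrate (k = 0.0138 M⁻¹ s⁻¹, Ea = 64.0 kJ mol⁻¹)
    catalyst intermediate B → free catalyst + second product (k = 0.0216 s⁻¹, Ea = 97.0 kJ mol⁻¹)
    starting material → uncatalysed product (k = 4.02 × 10⁻⁶ s⁻¹, Ea = 120 kJ mol⁻¹)
    starting material + free catalyst ⇌ catalyst intermediate A (K = 4100 M⁻¹, k = 3.67 M⁻¹ s⁻¹, Ea = 50.0 kJ mol⁻¹, ΔH = −7.00 kJ mol⁻¹)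
    second substrate + free catalyst ⇌ catalyst intermediate B (K = 7.21 M⁻¹, k = 13.1 M⁻¹ s⁻¹, Ea = 55.0 kJ mol⁻¹, ΔH = −20.0 kJ mol⁻¹)
    catalyst intermediate A → free catalyst + target (k = 0.00443 s⁻¹, Ea = 101 kJ mol⁻¹)
    (constants at 100 °C)

In cedar, our pace needs 1.79 h for half a charge, while the passing of starting material and protic impurity into quenched substrate alone, with the other concentrations held at their charge, gives starting material a half-life of 3.2 h, which is longer. At 2.00 h, cedar holds 54.8% target against 14.5% quenched substrate. For a repeat of ash at 95 °C, Monday's pace stands unwarmed and gives 38.2% in 2.0 h, short of the charge. That flask holds 36.9% target and 46.5% starting material.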